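**Retrosynthetic overview**
1. The Z-enone comes from Lindlar semihydrogenation of ynone 45. The ynone carbons come from an acetylide addition to a neopentyl aldehyde on the cyclopentane.
2. The central ketone is made by an aldol of the allyl ester enolate of 20 with chromenylacetaldehyde 38. Oxidation and Pd(0) deallylation/decarboxylation follow, and the ester carbon is sacrificial.
3. Cyclopentane half: a ketoreductase desymmetrises achiral dione 2 and sets the first quaternary centre. A temporary second carbocycle (Wacker, then aldol) forces cis delivery of the second methyl by a cuprate. Ozonolysis of the regiodefined silyl enol ether then cuts that ring.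
4. Chromene half: a B-alkyl Suzuki coupling gives the Z-allylic alcohol, which undergoes catalytic Sharpless epoxidation. A 6-exo phenol opening with inversion builds the pyran, and DDQ gives the 2H-chromene.
5. Ring order: cyclopentane (bought), then the temporary cyclopentenone (closed in step 10, opened in step 12). Arene (bought), then oxirane (step 21), dihydropyran (step 22) and 2H-pyran (step 25).

Assumption: carbinol or alpha centres that are later oxidised or removed (C-1 of 5 and 6, the propargylic carbinol of 19, 20 and 39–44, and the aldol centres of 40–42) are carried as epimer mixtures and drawn without configuration.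

**Cyclopentane half**

Step 1
Reactants: 1 2-methylcyclopentane-1,3-dione
Product: 2 2-allyl-2-methylcyclopentane-1,3-dione
Conditions: allyl bromide, 1 M aq NaOH, rt, 24 h
Reagents that add atoms: allyl bromide, C=CCBr
Why: C-alkylation of the stabilised 1,3-diketone enolate with a soft allylic halide gives the achiral, prochiral dione, and no stereocentre is formed.

Step 2
Reactants: 2 2-allyl-2-methylcyclopentane-1,3-dione
Product: 3 (2S,3S)-2-allyl-3-hydroxy-2-methylcyclopentan-1-one
Conditions: ketoreductase (Prelog-selective KRED), NADP+ (cat.), i-PrOH (10 vol %), KPi buffer pH 7.0, 30 °C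
Reagents that add atoms: none
Why: In this enzymatic desymmetrising carbonyl reduction the ketoreductase (an NADPH-dependent oxidoreductase) reduces one of the two enantiotopic C=O groups from one face, in the sense long known for yeast reductases on this dione, so it sets quaternary C-2 (S) and carbinol C-3 (S, OH cis to allyl) in >98 % ee.

Step 3
Reactants: 3 (2S,3S)-2-allyl-3-hydroxy-2-methylcyclopentan-1-one
Product: 4 (2S,3S)-2-allyl-3-(tert-butyldiphenylsilyloxy)-2-methylcyclopentan-1-one
Conditions: TBDPSCl, imidazole, DMAP (cat.), DMF, 40 °C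
Reagents that add atoms: tert-butyl(chloro)diphenylsilane, CC(C)(C)[Si](Cl)(c1ccccc1)c1ccccc1
Why: This is a standard silylation, and TBDPS is chosen because it does not migrate to the 1,3-related hydroxyl made in step 4, a migration that would swap the two ring oxygens and erode ee.

Step 4
Reactants: 4 (2S,3S)-2-allyl-3-(tert-butyldiphenylsilyloxy)-2-methylcyclopentan-1-one
Product: 5 (2R,3S)-2-allyl-3-(tert-butyldiphenylsilyloxy)-2-methylcyclopentan-1-ol (C-1 epimers)
Conditions: NaBH4, MeOH, 0 °C
Reagents that add atoms: none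
Why: Borohydride reduction of the ketone gives a new carbinol centre that does not matter because step 6 deletes it, and C-2 changes descriptor only through a priority change.

Step 5
Reactants: 5 (2R,3S)-2-allyl-3-(tert-butyldiphenylsilyloxy)-2-methylcyclopentan-1-ol (C-1 epimers)
Product: 6 O-[(2R,3S)-2-allyl-3-(tert-butyldiphenylsilyloxy)-2-methylcyclopentyl] 1H-imidazole-1-carbothioate (C-1 epimers)
Conditions: 1,1'-thiocarbonyldiimidazole, DMAP (cat.), ClCH2CH2Cl, 70 °C
Reagents that add atoms: 1,1'-thiocarbonyldiimidazole, S=C(n1ccnc1)n1ccnc1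
Why: Thioacylation under nearly neutral conditions, so no silyl shift occurs, gives the radical precursor for a Barton–McCombie deoxygenation.

Step 6
Reactants: 6 O-[(2R,3S)-2-allyl-3-(tert-butyldiphenylsilyloxy)-2-methylcyclopentyl] 1H-imidazole-1-carbothioate (C-1 epimers)
Product: 7 [(1S,2S)-2-allyl-2-methylcyclopentyl]oxy(tert-butyl)diphenylsilane
Conditions: n-Bu3SnH, AIBN (cat.), toluene, 100 °C
Reagents that add atoms: none
Why: In this Barton–McCombie deoxygenation the ring radical is of the 4-pentenyl type, whose 4-exo and 5-endo closures are far slower than H transfer from tin hydride, so the allyl group and both stereocentres survive.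

Step 7
Reactants: 7 [(1S,2S)-2-allyl-2-methylcyclopentyl]oxy(tert-butyl)diphenylsilane
Product: 8 1-[(1S,2S)-2-(tert-butyldiphenylsilyloxy)-1-methylcyclopentyl]propan-2-one
Conditions: PdCl2 (10 mol %), CuCl, O2 (1 atm), DMF/H2O 7:1, rt
Reagents that add atoms: water, O
Why: The Tsuji–Wacker oxidation of a terminal alkene on a neopentyl CH2 gives the Markovnikov methyl ketone.

Step 8
Reactants: 8 1-[(1S,2S)-2-(tert-butyldiphenylsilyloxy)-1-methylcyclopentyl]propan-2-one
Product: 9 1-[(1S,2S)-2-hydroxy-1-methylcyclopentyl]propan-2-one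
Conditions: TBAF, THF, rt
Reagents that add atoms: none
Why: Fluoride-driven desilylation works here because the Si–F bond is strong and nothing base-labile is present.

Step 9
Reactants: 9 1-[(1S,2S)-2-hydroxy-1-methylcyclopentyl]propan-2-one
Product: 10 (2S)-2-methyl-2-(2-oxopropyl)cyclopentan-1-one
Conditions: Dess–Martin periodinane, CH2Cl2, rt
Reagents that add atoms: none
Why: Dess–Martin oxidation turns the enzyme-made carbinol carbon into the ring ketone, so the carbonyl the enzyme left untouched has been deleted and the quaternary centre has the (S) sense the target needs.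

Step 10
Reactants: 10 (2S)-2-methyl-2-(2-oxopropyl)cyclopentan-1-one
Product: 11 (6aS)-6a-methyl-4,5,6,6a-tetrahydropentalen-2(1H)-one
Conditions: KOH (0.5 equiv), EtOH, reflux
Reagents that add atoms: none
Why: In this intramolecular aldol condensation of a 1,4-diketone the alternative bridged aldol cannot dehydrate and reverts, so the fused cyclopentenone is the sink and the non-enolisable quaternary centre is untouched.

Step 11
Reactants: 11 (6aS)-6a-methyl-4,5,6,6a-tetrahydropentalen-2(1H)-one
Product: 12 [(3aR,6aS)-3a,6a-dimethyl-1,3a,4,5,6,6a-hexahydropentalen-2-yl]oxytrimethylsilane (cis-fused)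
Conditions: Me2CuLi (CuI + 2 MeLi), TMSCl, Et2O/THF, −78 → −30 °C; cold aq NaHCO3/pentane work-up, used at once
Reagents that add atoms: methyllithium (as Me2CuLi), [Li]C; chlorotrimethylsilane, C[Si](C)(C)Cl
Why: In this TMSCl-accelerated Gilman conjugate addition a trans-bicyclo[3.3.0]octane is prohibitively strained, so methyl arrives cis to the angular methyl and sets the second quaternary centre, and silyl trapping fixes the enol C=C on the side of the new centre, which keeps the otherwise meso ketone chiral.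

Step 12
Reactants: 12 [(3aR,6aS)-3a,6a-dimethyl-1,3a,4,5,6,6a-hexahydropentalen-2-yl]oxytrimethylsilane (cis-fused)
Product: 14 2-[(1S,2S)-2-formyl-1,2-dimethylcyclopentyl]acetic acid, via trimethylsilyl ester aldehyde 13 (not isolated)
Conditions: O3, CH2Cl2, −78 °C; Me2S, → rt; aq THF work-up
Reagents that add atoms: ozone, [O-][O+]=O
Why: Ozonolysis of the electron-rich silyl enol ether cleaves only the regiodefined C=C and gives the CHO on the new quaternary carbon and the CH2CO2H arm on the old one.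

Step 13
Reactants: 14 2-[(1S,2S)-2-formyl-1,2-dimethylcyclopentyl]acetic acid
Product: 15 allyl 2-[(1S,2S)-2-formyl-1,2-dimethylcyclopentyl]acetate
Conditions: allyl bromide, K2CO3, DMF, rt
Reagents that add atoms: allyl bromide, C=CCBr
Why: The carboxylate is O-alkylated by SN2 and the aldehyde is non-enolisable, so it is inert to carbonate.

Step 14
Reactants: 16 2-methylbut-3-yn-2-ol
Product: 17 triethyl[(2-methylbut-3-yn-2-yl)oxy]silane
Conditions: TESCl, imidazole, DMAP (cat.), DMF, rt
Reagents that add atoms: chlorotriethylsilane, CC[Si](Cl)(CC)CC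
Why: Silylation of the unhindered tertiary propargylic alcohol removes its acidic proton for the later organolithium and enolate steps.

Step 15
Reactants: 15 allyl 2-[(1S,2S)-2-formyl-1,2-dimethylcyclopentyl]acetate; 17 triethyl[(2-methylbut-3-yn-2-yl)oxy]silane
Product: 20 allyl 2-[(1S,2S)-1,2-dimethyl-2-{4-methyl-1,4-bis(triethylsilyloxy)pent-2-yn-1-yl}cyclopentyl]acetate (carbinol epimers), via lithium acetylide 18 (not isolated), via lithium alkoxide 19 (not isolated)
Conditions: 17, n-BuLi, THF, −78 °C; add 15, −78 → −50 °C; TESOTf, −78 °C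
Reagents that add atoms: triethylsilyl triflate, CC[Si](CC)(CC)OS(=O)(=O)C(F)(F)F
Why: The slim lithium acetylide adds 1,2 to the non-enolisable aldehyde faster than it attacks the ester, cold silylation of the alkoxide forestalls delta-lactonisation, and the new carbinol centre is oxidised away in step 32.

**Chromene half**

Step 16
Reactants: 21 4-methoxy-2-methylphenol
Product: 22 2-hydroxy-5-methoxy-3-methylbenzaldehyde
Conditions: MgCl2, Et3N, (CH2O)n, MeCN, reflux; 1 M HCl
Reagents that add atoms: paraformaldehyde (as formaldehyde), C=O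
Why: In this Casnati–Skattebøl ortho-formylation the magnesium phenoxide delivers formaldehyde only to the single free ortho position.

Step 17
Reactants: 22 2-hydroxy-5-methoxy-3-methylbenzaldehyde
Product: 23 2-(benzyloxy)-5-methoxy-3-methylbenzaldehyde
Conditions: BnBr, K2CO3, DMF, 50 °C
Reagents that add atoms: benzyl bromide, BrCc1ccccc1
Why: This Williamson etherification installs a benzyl group that survives ylide, borane, aqueous base and Ti/TBHP and later leaves under neutral hydrogenolysis.

Step 18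
Reactants: 23 2-(benzyloxy)-5-methoxy-3-methylbenzaldehyde
Product: 24 2-(benzyloxy)-1-ethenyl-5-methoxy-3-methylbenzene
Conditions: MePPh3Br, KOt-Bu, THF, 0 °C → rt
Reagents that add atoms: methyltriphenylphosphonium bromide, C[P+](c1ccccc1)(c1ccccc1)c1ccccc1.[Br-]
Why: This is a Wittig methylenation of an aromatic aldehyde.

Step 19
Reactants: 25 but-2-yn-1-ol
Product: 27 (Z)-3-iodobut-2-en-1-ol, via cyclic vinylalanate 26 (not isolated)
Conditions: Red-Al, THF, 0 °C → rt; I2, −78 °C; Rochelle salt work-up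
Reagents that add atoms: iodine, II
Why: Alkoxide-directed trans-hydroalumination puts Al on C-3, and iodinolysis with retention leaves iodine cis to CH2OH.

Step 20
Reactants: 24 2-(benzyloxy)-1-ethenyl-5-methoxy-3-methylbenzene; 27 (Z)-3-iodobut-2-en-1-ol
Product: 29 (Z)-5-[2-(benzyloxy)-5-methoxy-3-methylphenyl]-3-methylpent-2-en-1-ol, via B-alkyl-9-BBN 28 (not isolated)
Conditions: 24, 9-BBN, THF, rt; then 27, PdCl2(dppf) (5 mol %), AsPh3 (cat.), Cs2CO3, DMF/H2O, rt → 50 °C
Reagents that add atoms: none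
Why: Anti-Markovnikov hydroboration of the styrene followed by a B-alkyl Suzuki–Miyaura coupling with retention of the vinyl iodide geometry gives a single trisubstituted Z-olefin.

Step 21
Reactants: 29 (Z)-5-[2-(benzyloxy)-5-methoxy-3-methylphenyl]-3-methylpent-2-en-1-ol
Product: 30 [(2S,3R)-3-{2-[2-(benzyloxy)-5-methoxy-3-methylphenyl]ethyl}-3-methyloxiran-2-yl]methanol
Conditions: Ti(Oi-Pr)4 (10 mol %), L-(+)-DET (12 mol %), t-BuOOH, 4 Å MS, CH2Cl2, −20 °C
Reagents that add atoms: tert-butyl hydroperoxide, CC(C)(C)OO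
Why: In the catalytic Katsuki–Sharpless epoxidation L-(+)-tartrate gives the 2S face, which on a nerol-type Z-olefin means the (2S,3R)-epoxide in about 92–95 % ee, so both centres are set by the catalyst.

Step 22
Reactants: 30 [(2S,3R)-3-{2-[2-(benzyloxy)-5-methoxy-3-methylphenyl]ethyl}-3-methyloxiran-2-yl]methanol
Product: 32 (1S)-1-[(2S)-6-methoxy-2,8-dimethylchroman-2-yl]ethane-1,2-diol, via free phenol epoxide 31 (not isolated)
Conditions: H2 (1 atm), 10 % Pd/C, EtOAc, rt; filter; CSA (10 mol %), CH2Cl2, 0 °C; recrystallise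
Reagents that add atoms: none
Why: After hydrogenolysis, the acid-catalysed 6-exo-tet epoxide opening by the phenol occurs at the tertiary carbon, where exo and electronic preferences agree, with clean inversion (3R → 2S), and the C–O bond of the secondary carbinol is not touched.

Step 23
Reactants: 32 (1S)-1-[(2S)-6-methoxy-2,8-dimethylchroman-2-yl]ethane-1,2-diol
Product: 33 (2S)-6-methoxy-2,8-dimethylchromane-2-carbaldehyde
Conditions: NaIO4, THF/H2O, 0 °C → rt
Reagents that add atoms: none
Why: The Malaprade glycol cleavage gives an aldehyde whose alpha-carbon is quaternary and cannot epimerise.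

Step 24
Reactants: 33 (2S)-6-methoxy-2,8-dimethylchromane-2-carbaldehyde
Product: 34 (2S)-2-ethenyl-6-methoxy-2,8-dimethylchromane
Conditions: MePPh3Br, KOt-Bu, THF, 0 °C → rt
Reagents that add atoms: methyltriphenylphosphonium bromide, C[P+](c1ccccc1)(c1ccccc1)c1ccccc1.[Br-]
Why: This is a Wittig methylenation of a hindered but non-enolisable alpha-aryloxy aldehyde.

Step 25
Reactants: 34 (2S)-2-ethenyl-6-methoxy-2,8-dimethylchromane
Product: 35 (2R)-2-ethenyl-6-methoxy-2,8-dimethyl-2H-chromene
Conditions: DDQ (1.3 equiv), benzene, reflux, 3 h, dark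
Reagents that add atoms: none
Why: In this DDQ dehydrogenation hydride leaves from benzylic C-4, the cation is stabilised by the ortho ring oxygen and H-3 is then lost, while C-2 is quaternary and keeps its geometry so that only the descriptor changes.

Step 26
Reactants: 35 (2R)-2-ethenyl-6-methoxy-2,8-dimethyl-2H-chromene
Product: 37 2-[(2R)-6-methoxy-2,8-dimethyl-2H-chromen-2-yl]ethan-1-ol, via alkylborane 36 (not isolated)
Conditions: 9-BBN (1.1 equiv), THF, 0 °C → rt; 3 M NaOH, 30 % H2O2, 0 °C
Reagents that add atoms: hydrogen peroxide, OO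
Why: In this Brown hydroboration–oxidation 9-BBN takes the monosubstituted vinyl group far faster than the cis-disubstituted styrenyl C3=C4 bond and places boron at the terminus.

Step 27
Reactants: 37 2-[(2R)-6-methoxy-2,8-dimethyl-2H-chromen-2-yl]ethan-1-ol
Product: 38 2-[(2R)-6-methoxy-2,8-dimethyl-2H-chromen-2-yl]acetaldehyde
Conditions: Dess–Martin periodinane, NaHCO3, CH2Cl2, 0 °C → rt
Reagents that add atoms: none
Why: Buffered Dess–Martin oxidation is base-free, so the beta-aryloxy aldehyde does not undergo E1cB ring opening.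

**Union and endgame**

Step 28
Reactants: 20 allyl 2-[(1S,2S)-1,2-dimethyl-2-{4-methyl-1,4-bis(triethylsilyloxy)pent-2-yn-1-yl}cyclopentyl]acetate (carbinol epimers); 38 2-[(2R)-6-methoxy-2,8-dimethyl-2H-chromen-2-yl]acetaldehyde
Product: 40 allyl 2-[(1S,2S)-1,2-dimethyl-2-{4-methyl-1,4-bis(triethylsilyloxy)pent-2-yn-1-yl}cyclopentyl]-3-hydroxy-4-[(2R)-6-methoxy-2,8-dimethyl-2H-chromen-2-yl]butanoate (epimer mixture), via lithium enolate 39 (not isolated)
Conditions: 20, LDA (1.1 equiv), THF, −78 °C, 45 min; 38, −78 °C, 30 min; AcOH/THF quench at −78 °C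
Reagents that add atoms: none
Why: In this lithium ester-enolate aldol addition the ester stabilises the otherwise inaccessible neopentyl carbanion, carbonyl addition at −78 °C outruns enolisation of 38 and Ireland–Claisen shift of the allyl ester, and both new centres are erased in steps 29 and 30.

Step 29
Reactants: 40 the aldol adduct of step 28
Product: 41 allyl 2-[(1S,2S)-1,2-dimethyl-2-{4-methyl-1,4-bis(triethylsilyloxy)pent-2-yn-1-yl}cyclopentyl]-4-[(2R)-6-methoxy-2,8-dimethyl-2H-chromen-2-yl]-3-oxobutanoate (epimer mixture)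
Conditions: Dess–Martin periodinane, NaHCO3, CH2Cl2, rt
Reagents that add atoms: none
Why: Dess–Martin oxidation of the beta-hydroxy ester runs under neutral conditions that cause neither retro-aldol nor retro-oxa-Michael reaction.

Step 30
Reactants: 41 the allyl beta-keto ester of step 29
Product: 43 1-[(1S,2S)-1,2-dimethyl-2-{4-methyl-1,4-bis(triethylsilyloxy)pent-2-yn-1-yl}cyclopentyl]-3-[(2R)-6-methoxy-2,8-dimethyl-2H-chromen-2-yl]propan-2-one (carbinol epimers), via beta-keto acid 42 (not isolated)
Conditions: Pd(PPh3)4 (5 mol %), morpholine (3 equiv), THF, 0 °C → rt, 1 h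
Reagents that add atoms: none
Why: In this Tsuji-type Pd(0) deallylation excess morpholine captures the pi-allyl unit, the beta-keto acid loses CO2 at room temperature, and the unhindered allyl ester ionises far faster than the hindered cyclic allyl aryl ether of the chromene.

Step 31
Reactants: 43 the bis-TES ketone of step 30
Product: 44 1-[(1S,2S)-2-(1,4-dihydroxy-4-methylpent-2-yn-1-yl)-1,2-dimethylcyclopentyl]-3-[(2R)-6-methoxy-2,8-dimethyl-2H-chromen-2-yl]propan-2-one (carbinol epimers)
Conditions: HF·pyridine, pyridine, THF, 0 °C → rt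
Reagents that add atoms: none
Why: Buffered fluoride desilylation removes both TES ethers without the base that would open the beta-aryloxy ketone.

Step 32
Reactants: 44 the propargylic diol of step 31
Product: 45 1-[(1S,2S)-2-{3-[(2R)-6-methoxy-2,8-dimethyl-2H-chromen-2-yl]-2-oxopropyl}-1,2-dimethylcyclopentyl]-4-hydroxy-4-methylpent-2-yn-1-one
Conditions: Dess–Martin periodinane, NaHCO3, CH2Cl2, 0 °C → rt
Reagents that add atoms: none
Why: Dess–Martin oxidation takes the secondary propargylic alcohol while the tertiary alcohol cannot be oxidised, and the epimer mixture converges to one compound.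

Step 33
Reactants: 45 the ynone of step 32
Product: 46 (2Z)-1-[(1S,2S)-2-{3-[(2R)-6-methoxy-2,8-dimethyl-2H-chromen-2-yl]-2-oxopropyl}-1,2-dimethylcyclopentyl]-4-hydroxy-4-methylpent-2-en-1-one (CNP0137762.2)
Conditions: H2 (1 atm, 1.0 equiv uptake), Lindlar catalyst, quinoline, EtOAc, 0 °C, dark
Reagents that add atoms: none
Why: In the Lindlar semihydrogenation syn addition of H2 to the alkyne gives the Z-enone, and the poisoned catalyst leaves the chromene C3=C4 bond alone.

**Compound list**
1 | 2-methylcyclopentane-1,3-dione | CC1C(=O)CCC1=O | starting material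
2 | 2-allyl-2-methylcyclopentane-1,3-dione | C=CCC1(C)C(=O)CCC1=O | intermediate
3 | (2S,3S)-2-allyl-3-hydroxy-2-methylcyclopentan-1-one | O=C1CC[C@H](O)[C@]1(C)CC=C | intermediate
4 | (2S,3S)-2-allyl-3-(tert-butyldiphenylsilyloxy)-2-methylcyclopentan-1-one | O=C1CC[C@H](O[Si](c2ccccc2)(c2ccccc2)C(C)(C)C)[C@]1(C)CC=C | intermediate
5 | (2R,3S)-2-allyl-3-(tert-butyldiphenylsilyloxy)-2-methylcyclopentan-1-ol (C-1 epimers) | OC1CC[C@H](O[Si](c2ccccc2)(c2ccccc2)C(C)(C)C)[C@]1(C)CC=C | intermediate
6 | O-[(2R,3S)-2-allyl-3-(tert-butyldiphenylsilyloxy)-2-methylcyclopentyl] 1H-imidazole-1-carbothioate (C-1 epimers) | S=C(OC1CC[C@H](O[Si](c2ccccc2)(c2ccccc2)C(C)(C)C)[C@]1(C)CC=C)n1ccnc1 | intermediate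
7 | [(1S,2S)-2-allyl-2-methylcyclopentyl]oxy(tert-butyl)diphenylsilane | C1CC[C@H](O[Si](c2ccccc2)(c2ccccc2)C(C)(C)C)[C@]1(C)CC=C | intermediate
8 | 1-[(1S,2S)-2-(tert-butyldiphenylsilyloxy)-1-methylcyclopentyl]propan-2-one | C1CC[C@H](O[Si](c2ccccc2)(c2ccccc2)C(C)(C)C)[C@]1(C)CC(C)=O | intermediate
9 | 1-[(1S,2S)-2-hydroxy-1-methylcyclopentyl]propan-2-one | C1CC[C@H](O)[C@]1(C)CC(C)=O | intermediate
10 | (2S)-2-methyl-2-(2-oxopropyl)cyclopentan-1-one | CC(=O)C[C@]1(C)CCCC1=O | intermediate
11 | (6aS)-6a-methyl-4,5,6,6a-tetrahydropentalen-2(1H)-one | O=C1C=C2CCC[C@@]2(C)C1 | intermediate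
12 | [(3aR,6aS)-3a,6a-dimethyl-1,3a,4,5,6,6a-hexahydropentalen-2-yl]oxytrimethylsilane | C[Si](C)(C)OC1=C[C@@]2(C)CCC[C@@]2(C)C1 | intermediate
13 | trimethylsilyl 2-[(1S,2S)-2-formyl-1,2-dimethylcyclopentyl]acetate | C[Si](C)(C)OC(=O)C[C@]1(C)CCC[C@]1(C)C=O | intermediate
14 | 2-[(1S,2S)-2-formyl-1,2-dimethylcyclopentyl]acetic acid | OC(=O)C[C@]1(C)CCC[C@]1(C)C=O | intermediate
15 | allyl 2-[(1S,2S)-2-formyl-1,2-dimethylcyclopentyl]acetate | C=CCOC(=O)C[C@]1(C)CCC[C@]1(C)C=O | intermediate
16 | 2-methylbut-3-yn-2-ol | C#CC(C)(C)O | starting material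
17 | triethyl[(2-methylbut-3-yn-2-yl)oxy]silane | C#CC(C)(C)O[Si](CC)(CC)CC | intermediate
18 | lithium acetylide of 17 | [Li]C#CC(C)(C)O[Si](CC)(CC)CC | intermediate
19 | lithium alkoxide from 15 and 18 (carbinol epimers) | C=CCOC(=O)C[C@]1(C)CCC[C@]1(C)C([O-])C#CC(C)(C)O[Si](CC)(CC)CC.[Li+] | intermediate
20 | allyl 2-[(1S,2S)-1,2-dimethyl-2-{4-methyl-1,4-bis(triethylsilyloxy)pent-2-yn-1-yl}cyclopentyl]acetate (carbinol epimers) | C=CCOC(=O)C[C@]1(C)CCC[C@]1(C)C(O[Si](CC)(CC)CC)C#CC(C)(C)O[Si](CC)(CC)CC | intermediate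
21 | 4-methoxy-2-methylphenol | COc1ccc(O)c(C)c1 | starting material
22 | 2-hydroxy-5-methoxy-3-methylbenzaldehyde | COc1cc(C)c(O)c(C=O)c1 | intermediate
23 | 2-(benzyloxy)-5-methoxy-3-methylbenzaldehyde | COc1cc(C)c(OCc2ccccc2)c(C=O)c1 | intermediate
24 | 2-(benzyloxy)-1-ethenyl-5-methoxy-3-methylbenzene | COc1cc(C)c(OCc2ccccc2)c(C=C)c1 | intermediate
25 | but-2-yn-1-ol | CC#CCO | starting material
26 | sodium cyclic vinylalanate (1,2-oxaluminole ate complex) | [Na+].CC1=CCO[Al-]1(OCCOC)OCCOC | intermediate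
27 | (Z)-3-iodobut-2-en-1-ol | C/C(I)=C/CO | intermediate
28 | 9-{2-[2-(benzyloxy)-5-methoxy-3-methylphenyl]ethyl}-9-borabicyclo[3.3.1]nonane | COc1cc(C)c(OCc2ccccc2)c(CCB2C3CCCC2CCC3)c1 | intermediate
29 | (Z)-5-[2-(benzyloxy)-5-methoxy-3-methylphenyl]-3-methylpent-2-en-1-ol | COc1cc(C)c(OCc2ccccc2)c(CC/C(C)=C\CO)c1 | intermediate
30 | [(2S,3R)-3-{2-[2-(benzyloxy)-5-methoxy-3-methylphenyl]ethyl}-3-methyloxiran-2-yl]methanol | OC[C@@H]1O[C@]1(C)CCc1cc(OC)cc(C)c1OCc1ccccc1 | intermediate
31 | 2-{2-[(2R,3S)-3-(hydroxymethyl)-2-methyloxiran-2-yl]ethyl}-4-methoxy-6-methylphenol | OC[C@@H]1O[C@]1(C)CCc1cc(OC)cc(C)c1O | intermediate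
32 | (1S)-1-[(2S)-6-methoxy-2,8-dimethylchroman-2-yl]ethane-1,2-diol | COc1cc(C)c2c(c1)CC[C@@](C)([C@@H](O)CO)O2 | intermediate
33 | (2S)-6-methoxy-2,8-dimethylchromane-2-carbaldehyde | COc1cc(C)c2c(c1)CC[C@@](C)(C=O)O2 | intermediate
34 | (2S)-2-ethenyl-6-methoxy-2,8-dimethylchromane | COc1cc(C)c2c(c1)CC[C@@](C)(C=C)O2 | intermediate
35 | (2R)-2-ethenyl-6-methoxy-2,8-dimethyl-2H-chromene | COc1cc(C)c2c(c1)C=C[C@@](C)(C=C)O2 | intermediate
36 | 9-{2-[(2R)-6-methoxy-2,8-dimethyl-2H-chromen-2-yl]ethyl}-9-borabicyclo[3.3.1]nonane | COc1cc(C)c2c(c1)C=C[C@@](C)(CCB1C3CCCC1CCC3)O2 | intermediate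
37 | 2-[(2R)-6-methoxy-2,8-dimethyl-2H-chromen-2-yl]ethan-1-ol | COc1cc(C)c2c(c1)C=C[C@@](C)(CCO)O2 | intermediate
38 | 2-[(2R)-6-methoxy-2,8-dimethyl-2H-chromen-2-yl]acetaldehyde | COc1cc(C)c2c(c1)C=C[C@@](C)(CC=O)O2 | intermediate
39 | lithium enolate of 20 | C=CCOC([O-])=C[C@]1(C)CCC[C@]1(C)C(O[Si](CC)(CC)CC)C#CC(C)(C)O[Si](CC)(CC)CC.[Li+] | intermediate
40 | aldol adduct (allyl beta-hydroxy ester, epimer mixture) | COc1cc(C)c2c(c1)C=C[C@@](C)(CC(O)C(C(=O)OCC=C)[C@]1(C)CCC[C@]1(C)C(O[Si](CC)(CC)CC)C#CC(C)(C)O[Si](CC)(CC)CC)O2 | intermediate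
41 | allyl beta-keto ester (epimer mixture) | COc1cc(C)c2c(c1)C=C[C@@](C)(CC(=O)C(C(=O)OCC=C)[C@]1(C)CCC[C@]1(C)C(O[Si](CC)(CC)CC)C#CC(C)(C)O[Si](CC)(CC)CC)O2 | intermediate
42 | beta-keto acid (epimer mixture) | COc1cc(C)c2c(c1)C=C[C@@](C)(CC(=O)C(C(=O)O)[C@]1(C)CCC[C@]1(C)C(O[Si](CC)(CC)CC)C#CC(C)(C)O[Si](CC)(CC)CC)O2 | intermediate
43 | bis-TES ketone (carbinol epimers) | COc1cc(C)c2c(c1)C=C[C@@](C)(CC(=O)C[C@]1(C)CCC[C@]1(C)C(O[Si](CC)(CC)CC)C#CC(C)(C)O[Si](CC)(CC)CC)O2 | intermediate
44 | propargylic diol ketone (carbinol epimers) | COc1cc(C)c2c(c1)C=C[C@@](C)(CC(=O)C[C@]1(C)CCC[C@]1(C)C(O)C#CC(C)(C)O)O2 | intermediate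
45 | ynone | COc1cc(C)c2c(c1)C=C[C@@](C)(CC(=O)C[C@]1(C)CCC[C@]1(C)C(=O)C#CC(C)(C)O)O2 | intermediate
46 | CNP0137762.2 | COc1cc(C)c2c(c1)C=C[C@@](C)(CC(=O)C[C@]1(C)CCC[C@]1(C)C(=O)/C=C\C(C)(C)O)O2 | target

**Totals**
Total step count: 33.
Longest linear sequence: 20 steps (steps 1–13, 15 and 28–33).

**The three steps most likely to fail**

Step 11, the cuprate addition next to a quaternary centre. The beta-carbon is fully substituted and neopentyl, so the addition may stall. Any acid-catalysed shift of the TMS enol ether to its regioisomer gives its mirror image and erodes ee.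

Step 28, the aldol of a very hindered ester enolate with an enolisable beta-aryloxy aldehyde. The addition may be slow, and retro-aldol or enolisation of 38 may take over.

The fallback sets out from 20 and replaces the stabilised carbanion by a true neopentyllithium. Pd(PPh3)4/morpholine frees the carboxylic acid F1. N-hydroxypyridine-2-thione and DCC give the Barton ester F2. Irradiation with CHI3 gives, by decarboxylative iodination, the neopentyl iodide F3, because iodine transfer outruns 5-exo-dig closure. t-BuLi (2.0 equiv, Et2O/pentane, −78 °C) followed by 38 gives the secondary alcohol F4. Buffered Dess–Martin oxidation of F4 brings the route back at 43.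

Step 33, the semihydrogenation of a conjugated ynone with a free gamma-hydroxyl. Risks are over-reduction, Z to E drift and closure to the cyclic hemiketal on the catalyst.

The fallback sets out from 44 and reduces before oxidising. Lindlar hydrogenation, or Zn(Cu/Ag) in aqueous MeOH, acts on the non-conjugated alkyne and gives the (Z)-ene-1,4-diol F5. Activated MnO2 in CH2Cl2 then oxidises only the secondary allylic alcohol. This brings the route back at 46 without passing through 45.

**Further compounds**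
F1 | step 28 | 2-[(1S,2S)-1,2-dimethyl-2-{4-methyl-1,4-bis(triethylsilyloxy)pent-2-yn-1-yl}cyclopentyl]acetic acid (carbinol epimers) | OC(=O)C[C@]1(C)CCC[C@]1(C)C(O[Si](CC)(CC)CC)C#CC(C)(C)O[Si](CC)(CC)CC
F2 | step 28 | 2-thioxopyridin-1(2H)-yl ester of F1 (Barton ester) | O=C(C[C@]1(C)CCC[C@]1(C)C(O[Si](CC)(CC)CC)C#CC(C)(C)O[Si](CC)(CC)CC)On1ccccc1=S
F3 | step 28 | 1-[(1S,2R)-2-(iodomethyl)-1,2-dimethylcyclopentyl]-4-methyl-1,4-bis(triethylsilyloxy)pent-2-yne (carbinol epimers) | IC[C@]1(C)CCC[C@]1(C)C(O[Si](CC)(CC)CC)C#CC(C)(C)O[Si](CC)(CC)CC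
F4 | step 28 | secondary alcohol corresponding to ketone 43 (carbinol epimers) | COc1cc(C)c2c(c1)C=C[C@@](C)(CC(O)C[C@]1(C)CCC[C@]1(C)C(O[Si](CC)(CC)CC)C#CC(C)(C)O[Si](CC)(CC)CC)O2
F5 | step 33 | (Z)-ene-1,4-diol corresponding to 44 (carbinol epimers) | COc1cc(C)c2c(c1)C=C[C@@](C)(CC(=O)C[C@]1(C)CCC[C@]1(C)C(O)/C=C\C(C)(C)O)O2
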